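**Strategy**

The chain (numbered from benzylic C1' to the CH2OH carbon C16') is cut at C1'–C2' and at the C3'–methyl bond. The feature used is the (E)-trisubstituted C2'=C3' alkene lying between the benzene ring and the C5' carbinol: a terminal alkyne spanning C2'–C3' is methylaluminated syn and the resulting alkenylalane is joined to a benzylic chloride of the ring under nickel catalysis, so two C–C bonds and the E geometry arise in one flask with no allylic electrophile. The precursor is the C2'–C16' homopropargylic alkyne, (S) at C5', both hydroxyls as TBS ethers; the ring enters as 2,5-dimethoxy-3-methylbenzyl chloride, unmasked at the end.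

Key step: step 11

Assumption: the (S)-configured phosphoric acid in step 5 is taken to direct the allenyl group to the Si face of enal 5, by analogy with the (R)-acid giving Re-face addition to aryl and alkenyl aldehydes; the configuration of 8 is to be confirmed on its MTPA esters, and the antipodal acid is used if the sense proves reversed.

**Route**

Step 1
Reactants: 1 (2E,6E)-farnesyl acetate
Product: 2 (2E,6E,10E)-12-hydroxy-3,7,11-trimethyldodeca-2,6,10-trien-1-yl acetate
Conditions: SeO2 (cat.), t-BuOOH, salicylic acid (cat.), CH2Cl2, 0 °C to rt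
Reagents that add atoms: tert-butyl hydroperoxide, CC(C)(C)OO (oxygen relayed by selenium dioxide, O=[Se]=O)
Why: Riley-type allylic oxidation (ene reaction, then [2,3]-sigmatropic shift) should occur at the accessible terminal trisubstituted alkene, the C2 alkene being deactivated by the acetate, and the sigmatropic step delivers the (E)-allylic alcohol with the hydroxymethyl group trans to the chain.

Step 2
Reactants: 2 (2E,6E,10E)-12-hydroxy-3,7,11-trimethyldodeca-2,6,10-trien-1-yl acetate
Product: 3 (2E,6E,10E)-12-(tert-butyldimethylsilyloxy)-3,7,11-trimethyldodeca-2,6,10-trien-1-yl acetate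
Conditions: TBSCl, imidazole, CH2Cl2, 0 °C to rt
Reagents that add atoms: tert-butyldimethylsilyl chloride, CC(C)(C)[Si](C)(C)Cl
Why: Imidazole-promoted silylation of an unhindered primary allylic alcohol is routine and leaves the acetate untouched.

Step 3
Reactants: 3 (2E,6E,10E)-12-(tert-butyldimethylsilyloxy)-3,7,11-trimethyldodeca-2,6,10-trien-1-yl acetate
Product: 4 (2E,6E,10E)-12-(tert-butyldimethylsilyloxy)-3,7,11-trimethyldodeca-2,6,10-trien-1-ol
Conditions: K2CO3, MeOH, rt
Reagents that add atoms: none
Why: Base-catalysed transesterification with methanol removes the allylic acetate, while the primary TBS ether is stable to K2CO3 in methanol.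

Step 4
Reactants: 4 (2E,6E,10E)-12-(tert-butyldimethylsilyloxy)-3,7,11-trimethyldodeca-2,6,10-trien-1-ol
Product: 5 (2E,6E,10E)-12-(tert-butyldimethylsilyloxy)-3,7,11-trimethyldodeca-2,6,10-trienal
Conditions: MnO2 (activated, excess), CH2Cl2, rt
Reagents that add atoms: none
Why: Activated MnO2 oxidises the allylic alcohol selectively to the enal without isomerising the C2 alkene, and the silyl ether and isolated alkenes are inert.

Step 5
Reactants: 5 (2E,6E,10E)-12-(tert-butyldimethylsilyloxy)-3,7,11-trimethyldodeca-2,6,10-trienal; 6 allenylboronic acid pinacol ester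
Product: 8 (4S,5E,9E,13E)-15-(tert-butyldimethylsilyloxy)-6,10,14-trimethylpentadeca-5,9,13-trien-1-yn-4-ol, via pinacol borate ester 7 (not isolated)
Conditions: (S)-3,3'-bis(2,4,6-triisopropylphenyl)-1,1'-binaphthyl-2,2'-diyl hydrogen phosphate (10 mol %), 4 Å MS, toluene, −20 to 0 °C; aq. NaHCO3 work-up
Reagents that add atoms: allenylboronic acid pinacol ester (6), C=C=CB1OC(C)(C)C(C)(C)O1
Why: Brønsted acid-catalysed enantioselective propargylboration, in which the chiral phosphoric acid binds a boronate oxygen and the formyl hydrogen and the allenyl unit is delivered through a closed six-membered SE2' transition state to the Si face of the aldehyde, setting (S)-C5' by catalyst control and giving only the homopropargylic 1,2-adduct.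

Step 6
Reactants: 8 (4S,5E,9E,13E)-15-(tert-butyldimethylsilyloxy)-6,10,14-trimethylpentadeca-5,9,13-trien-1-yn-4-ol
Product: 9 (4S,5E,9E,13E)-4,15-bis(tert-butyldimethylsilyloxy)-6,10,14-trimethylpentadeca-5,9,13-trien-1-yne
Conditions: TBSCl, imidazole, DMAP (cat.), DMF, rt
Reagents that add atoms: tert-butyldimethylsilyl chloride, CC(C)(C)[Si](C)(C)Cl
Why: Silylation of the secondary carbinol does not touch the C5' configuration, and the bulky, weakly Lewis-basic TBS group matches the C16' ether (one later deprotection) and keeps the allylic oxygen from chelating or ionising during carbometalation.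

Step 7
Reactants: 10 4-methoxy-2-methylphenol
Product: 12 2-hydroxy-5-methoxy-3-methylbenzaldehyde, via ortho-hydroxymethyl phenol 11 (not isolated)
Conditions: MgCl2, Et3N, (CH2O)n, MeCN, reflux; aq. HCl work-up
Reagents that add atoms: paraformaldehyde (formaldehyde unit), C=O
Why: Magnesium-mediated ortho-formylation of phenols (Casnati–Skattebøl reaction), in which the magnesium phenoxide directs formaldehyde to the only free ortho position and the hydroxymethyl intermediate is oxidised in situ by a second formaldehyde through an Oppenauer-type hydride transfer.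

Step 8
Reactants: 12 2-hydroxy-5-methoxy-3-methylbenzaldehyde
Product: 13 2,5-dimethoxy-3-methylbenzaldehyde
Conditions: MeI, K2CO3, DMF, 40 °C
Reagents that add atoms: iodomethane, CI
Why: Williamson O-methylation of the phenoxide is reliable even for a phenol flanked by two ortho substituents.

Step 9
Reactants: 13 2,5-dimethoxy-3-methylbenzaldehyde
Product: 14 (2,5-dimethoxy-3-methylphenyl)methanol
Conditions: NaBH4, MeOH, 0 °C
Reagents that add atoms: none
Why: Borohydride reduction of an aryl aldehyde to the benzylic alcohol is clean and leaves the aryl ethers untouched.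

Step 10
Reactants: 14 (2,5-dimethoxy-3-methylphenyl)methanol
Product: 16 1-(chloromethyl)-2,5-dimethoxy-3-methylbenzene, via benzylic chlorosulfite 15 (not isolated)
Conditions: SOCl2, CH2Cl2, 0 °C to rt
Reagents that add atoms: thionyl chloride, O=S(Cl)Cl
Why: Chlorodehydroxylation through the chlorosulfite, which collapses readily at the electron-rich benzylic carbon; the chloride is to be used promptly.

Step 11
Reactants: 9 (4S,5E,9E,13E)-4,15-bis(tert-butyldimethylsilyloxy)-6,10,14-trimethylpentadeca-5,9,13-trien-1-yne; 17 trimethylaluminium; 16 1-(chloromethyl)-2,5-dimethoxy-3-methylbenzene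
Product: 19 1-[(2E,5S,6E,10E,14E)-5,16-bis(tert-butyldimethylsilyloxy)-3,7,11,15-tetramethylhexadeca-2,6,10,14-tetraen-1-yl]-2,5-dimethoxy-3-methylbenzene, via (E)-alkenyldimethylalane 18 (not isolated)
Conditions: AlMe3 (2.0 equiv), Cp2ZrCl2 (0.2 equiv), H2O (1.0 equiv), CH2Cl2, −20 to 0 °C; volatiles removed in vacuo; THF, 16 (1.2 equiv), NiCl2(PPh3)2 (5 mol %) pre-reduced with n-BuLi (10 mol %) to zerovalent nickel, 0 °C to rt
Reagents that add atoms: trimethylaluminium (17), C[Al](C)C
Why: The Cp2ZrCl2–AlMe3 pair forms a methylzirconium species that adds methyl and metal syn across the C2'≡C3' triple bond, methyl to internal C3' and metal to terminal C2', and exchange to aluminium leaves the (E)-alkenyldimethylalane 18; zerovalent nickel then inserts into the benzylic C–Cl bond of 16, the alkenyl group passes from aluminium to nickel, and reductive elimination forms C1'–C2' with retention of alkene geometry. The closest known reaction type is the Negishi zirconium-catalysed carboalumination of terminal alkynes followed by nickel-catalysed coupling of the alkenylalane with a benzylic chloride, as used to attach polyprenyl chains to protected hydroquinones. No ring is closed and no stereocentre is created; the (S) centre at C5' is a silyl ether away from the reacting carbons and is not touched. The step needs regioselectivity (methyl to C3'), syn addition (E alkene) and chemoselectivity for the alkyne over three trisubstituted alkenes; the first two are inherent to a terminal, non-propargylic alkyne, and unactivated trisubstituted alkenes do not undergo carboalumination under these conditions. The bulky TBS ethers should neither chelate the metals nor ionise at low temperature, and because the electrophile is benzylic there is no SN2' pathway and no E/Z question at C2'=C3'.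

Step 12
Reactants: 19 1-[(2E,5S,6E,10E,14E)-5,16-bis(tert-butyldimethylsilyloxy)-3,7,11,15-tetramethylhexadeca-2,6,10,14-tetraen-1-yl]-2,5-dimethoxy-3-methylbenzene
Product: 20 1-[(2E,5S,6E,10E,14E)-5,16-dihydroxy-3,7,11,15-tetramethylhexadeca-2,6,10,14-tetraen-1-yl]-2,5-dimethoxy-3-methylbenzene
Conditions: TBAF (3 equiv), THF, 0 °C to rt
Reagents that add atoms: none
Why: Fluoride-induced cleavage of both silyl ethers, driven by the strong Si–F bond, should leave aryl methyl ethers, alkenes and the C5' centre unaffected.

Step 13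
Reactants: 20 1-[(2E,5S,6E,10E,14E)-5,16-dihydroxy-3,7,11,15-tetramethylhexadeca-2,6,10,14-tetraen-1-yl]-2,5-dimethoxy-3-methylbenzene
Product: 21 2-[(2E,5S,6E,10E,14E)-5,16-dihydroxy-3,7,11,15-tetramethylhexadeca-2,6,10,14-tetraen-1-yl]-6-methylcyclohexa-2,5-diene-1,4-dione
Conditions: (NH4)2Ce(NO3)6 (2.5 equiv), MeCN–H2O, 0 °C, short reaction time; kept from light and base
Reagents that add atoms: water, O
Why: Oxidative demethylation of a 1,4-dimethoxyarene, in which tetravalent cerium removes two electrons from the electron-rich ring, water adds at the methoxy-bearing carbons and methanol is lost, a process expected to be much faster at 0 °C than oxidation of the allylic alcohols or alkenes.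

Step 14
Reactants: 21 2-[(2E,5S,6E,10E,14E)-5,16-dihydroxy-3,7,11,15-tetramethylhexadeca-2,6,10,14-tetraen-1-yl]-6-methylcyclohexa-2,5-diene-1,4-dione
Product: 22 2-[(2E,5S,6E,10E,14E)-5,16-dihydroxy-3,7,11,15-tetramethylhexadeca-2,6,10,14-tetraen-1-yl]-6-methylbenzene-1,4-diol
Conditions: Na2S2O4 (aq., excess), EtOAc–H2O, rt, argon
Reagents that add atoms: none
Why: Two-electron reduction of the quinone by dithionite in a two-phase system under argon should give the hydroquinone without touching alkenes, alcohols or the C5' centre.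

**Compound list**

1 | (2E,6E)-farnesyl acetate | CC(C)=CCC/C(C)=C/CC/C(C)=C/COC(C)=O | starting material
2 | (2E,6E,10E)-12-hydroxy-3,7,11-trimethyldodeca-2,6,10-trien-1-yl acetate | C/C(=C\CC/C(C)=C/CC/C(C)=C/COC(C)=O)CO | intermediate
3 | (2E,6E,10E)-12-(tert-butyldimethylsilyloxy)-3,7,11-trimethyldodeca-2,6,10-trien-1-yl acetate | C/C(=C\CC/C(C)=C/CC/C(C)=C/COC(C)=O)CO[Si](C)(C)C(C)(C)C | intermediate
4 | (2E,6E,10E)-12-(tert-butyldimethylsilyloxy)-3,7,11-trimethyldodeca-2,6,10-trien-1-ol | C/C(=C\CC/C(C)=C/CC/C(C)=C/CO)CO[Si](C)(C)C(C)(C)C | intermediate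
5 | (2E,6E,10E)-12-(tert-butyldimethylsilyloxy)-3,7,11-trimethyldodeca-2,6,10-trienal | C/C(=C\CC/C(C)=C/CC/C(C)=C/C=O)CO[Si](C)(C)C(C)(C)C | intermediate
6 | allenylboronic acid pinacol ester | C=C=CB1OC(C)(C)C(C)(C)O1 | starting material
7 | pinacol borate ester of 8 (O–B(pin) at C5', formed in the flask) | C/C(=C\CC/C(C)=C/CC/C(C)=C/[C@@H](OB1OC(C)(C)C(C)(C)O1)CC#C)CO[Si](C)(C)C(C)(C)C | intermediate
8 | (4S,5E,9E,13E)-15-(tert-butyldimethylsilyloxy)-6,10,14-trimethylpentadeca-5,9,13-trien-1-yn-4-ol | C/C(=C\CC/C(C)=C/CC/C(C)=C/[C@@H](O)CC#C)CO[Si](C)(C)C(C)(C)C | intermediate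
9 | (4S,5E,9E,13E)-4,15-bis(tert-butyldimethylsilyloxy)-6,10,14-trimethylpentadeca-5,9,13-trien-1-yne | C/C(=C\CC/C(C)=C/CC/C(C)=C/[C@@H](O[Si](C)(C)C(C)(C)C)CC#C)CO[Si](C)(C)C(C)(C)C | intermediate
10 | 4-methoxy-2-methylphenol | COc1ccc(O)c(C)c1 | starting material
11 | 2-(hydroxymethyl)-4-methoxy-6-methylphenol (present as its magnesium salt, formed in the flask) | OCc1cc(OC)cc(C)c1O | intermediate
12 | 2-hydroxy-5-methoxy-3-methylbenzaldehyde | O=Cc1cc(OC)cc(C)c1O | intermediate
13 | 2,5-dimethoxy-3-methylbenzaldehyde | O=Cc1cc(OC)cc(C)c1OC | intermediate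
14 | (2,5-dimethoxy-3-methylphenyl)methanol | OCc1cc(OC)cc(C)c1OC | intermediate
15 | 2,5-dimethoxy-3-methylbenzyl chlorosulfite (formed in the flask) | O=S(Cl)OCc1cc(OC)cc(C)c1OC | intermediate
16 | 1-(chloromethyl)-2,5-dimethoxy-3-methylbenzene | ClCc1cc(OC)cc(C)c1OC | intermediate
17 | trimethylaluminium | C[Al](C)C | starting material
18 | dimethyl[(1E,4S,5E,9E,13E)-4,15-bis(tert-butyldimethylsilyloxy)-2,6,10,14-tetramethylpentadeca-1,5,9,13-tetraen-1-yl]alumane (formed in the flask) | C/C(=C\CC/C(C)=C/CC/C(C)=C/[C@@H](O[Si](C)(C)C(C)(C)C)C/C(C)=C/[Al](C)C)CO[Si](C)(C)C(C)(C)C | intermediate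
19 | 1-[(2E,5S,6E,10E,14E)-5,16-bis(tert-butyldimethylsilyloxy)-3,7,11,15-tetramethylhexadeca-2,6,10,14-tetraen-1-yl]-2,5-dimethoxy-3-methylbenzene | C/C(=C\CC/C(C)=C/CC/C(C)=C/[C@@H](O[Si](C)(C)C(C)(C)C)C/C(C)=C/Cc1cc(OC)cc(C)c1OC)CO[Si](C)(C)C(C)(C)C | intermediate
20 | 1-[(2E,5S,6E,10E,14E)-5,16-dihydroxy-3,7,11,15-tetramethylhexadeca-2,6,10,14-tetraen-1-yl]-2,5-dimethoxy-3-methylbenzene | C/C(=C\CC/C(C)=C/CC/C(C)=C/[C@@H](O)C/C(C)=C/Cc1cc(OC)cc(C)c1OC)CO | intermediate
21 | 2-[(2E,5S,6E,10E,14E)-5,16-dihydroxy-3,7,11,15-tetramethylhexadeca-2,6,10,14-tetraen-1-yl]-6-methylcyclohexa-2,5-diene-1,4-dione | C/C(=C\CC/C(C)=C/CC/C(C)=C/[C@@H](O)C/C(C)=C/CC1=CC(=O)C=C(C)C1=O)CO | intermediate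
22 | 2-[(2E,5S,6E,10E,14E)-5,16-dihydroxy-3,7,11,15-tetramethylhexadeca-2,6,10,14-tetraen-1-yl]-6-methylbenzene-1,4-diol | C/C(=C\CC/C(C)=C/CC/C(C)=C/[C@@H](O)C/C(C)=C/Cc1cc(O)cc(C)c1O)CO | target

**Step count and risks**

Total step count: 14. Longest linear sequence: 10 steps (steps 1–6 and 11–14); the benzylic chloride is made in a 4-step side branch (steps 7–10).

Steps most likely to fail:

1. Step 11. The nickel stage may transfer methyl in place of the alkenyl group, the alane may be protonated before it couples, or the Lewis-acidic medium may ionise the allylic C5' silyl ether on prolonged exposure. Fallback: the two operations are separated and the polarity of the coupling is reversed. Setting out from alkyne 9, the methylalumination is kept, but alane 18 is quenched with iodine (THF, −30 °C) to give the isolable (1E,4S,5E,9E,13E)-alkenyl iodide F1. Chloride 16 is converted with zinc dust and LiCl in THF into (2,5-dimethoxy-3-methylbenzyl)zinc chloride F2. Negishi coupling of F1 with F2 under Pd(PPh3)4 (zerovalent palladium) in THF at rt should proceed with retention of geometry and rejoins the route at 19.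

2. Step 5. Facial discrimination may be insufficient for a β,β-disubstituted enal, or the catalysed addition may be slow enough for the uncatalysed racemic pathway to compete. Fallback: resolution replaces asymmetric catalysis. Setting out from enal 5, Barbier propargylation (propargyl bromide, zinc, THF–aq. NH4Cl) should give the racemic homopropargylic alcohol F3. Lipase-mediated acylation (Amano lipase PS, vinyl acetate, t-BuOMe, rt) should, by the usual size rule for lipases (large alkenyl, medium propargyl), esterify the (R)-carbinol to the (R)-acetate F4 and leave the (S)-alcohol. After chromatographic separation this is compound 8, where the route is rejoined.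

3. Step 13. Tetravalent cerium may over-oxidise the allylic carbinols or the electron-rich alkenes, the acidic medium may promote cyclisation of the side chain onto the ring oxygen, and the prenylquinone may isomerise to a chromenol on handling. Fallback: the oxidation is avoided by carrying the ring as silyl ethers. Setting out from aldehyde 12 (and alkyne 9), BBr3 in CH2Cl2 (−78 to 0 °C) should cleave the methyl ether to 2,5-dihydroxy-3-methylbenzaldehyde F5. TBSOTf and 2,6-lutidine then give 2,5-bis(tert-butyldimethylsilyloxy)-3-methylbenzaldehyde F6. NaBH4 at low temperature gives [2,5-bis(tert-butyldimethylsilyloxy)-3-methylphenyl]methanol F7. PPh3 and N-chlorosuccinimide in CH2Cl2 give 2,5-bis(tert-butyldimethylsilyloxy)-3-methylbenzyl chloride F8. The procedure of step 11 applied to 9 and F8 should give the tetrakis-TBS ether F9. A single fluoride treatment (TBAF buffered with AcOH, degassed THF, dithionite wash) should remove all four silyl groups and rejoins the route at target 22, bypassing steps 12–14.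

**Further compounds**

F1 | step 11 | (1E,4S,5E,9E,13E)-4,15-bis(tert-butyldimethylsilyloxy)-1-iodo-2,6,10,14-tetramethylpentadeca-1,5,9,13-tetraene | C/C(=C\CC/C(C)=C/CC/C(C)=C/[C@@H](O[Si](C)(C)C(C)(C)C)C/C(C)=C/I)CO[Si](C)(C)C(C)(C)C
F2 | step 11 | (2,5-dimethoxy-3-methylbenzyl)zinc chloride | Cl[Zn]Cc1cc(OC)cc(C)c1OC
F3 | step 5 | racemic (5E,9E,13E)-15-(tert-butyldimethylsilyloxy)-6,10,14-trimethylpentadeca-5,9,13-trien-1-yn-4-ol | C/C(=C\CC/C(C)=C/CC/C(C)=C/C(O)CC#C)CO[Si](C)(C)C(C)(C)C
F4 | step 5 | (4R,5E,9E,13E)-15-(tert-butyldimethylsilyloxy)-6,10,14-trimethylpentadeca-5,9,13-trien-1-yn-4-yl acetate | C/C(=C\CC/C(C)=C/CC/C(C)=C/[C@H](OC(C)=O)CC#C)CO[Si](C)(C)C(C)(C)C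
F5 | step 13 | 2,5-dihydroxy-3-methylbenzaldehyde | O=Cc1cc(O)cc(C)c1O
F6 | step 13 | 2,5-bis(tert-butyldimethylsilyloxy)-3-methylbenzaldehyde | O=Cc1cc(O[Si](C)(C)C(C)(C)C)cc(C)c1O[Si](C)(C)C(C)(C)C
F7 | step 13 | [2,5-bis(tert-butyldimethylsilyloxy)-3-methylphenyl]methanol | OCc1cc(O[Si](C)(C)C(C)(C)C)cc(C)c1O[Si](C)(C)C(C)(C)C
F8 | step 13 | 2,5-bis(tert-butyldimethylsilyloxy)-3-methylbenzyl chloride | ClCc1cc(O[Si](C)(C)C(C)(C)C)cc(C)c1O[Si](C)(C)C(C)(C)C
F9 | step 13 | 1-[(2E,5S,6E,10E,14E)-5,16-bis(tert-butyldimethylsilyloxy)-3,7,11,15-tetramethylhexadeca-2,6,10,14-tetraen-1-yl]-2,5-bis(tert-butyldimethylsilyloxy)-3-methylbenzene | C/C(=C\CC/C(C)=C/CC/C(C)=C/[C@@H](O[Si](C)(C)C(C)(C)C)C/C(C)=C/Cc1cc(O[Si](C)(C)C(C)(C)C)cc(C)c1O[Si](C)(C)C(C)(C)C)CO[Si](C)(C)C(C)(C)C
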